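## The problem

Compound 13 is a diaryl ketone in which a 4,5-dichloropyrrol-2-yl ring and a 1,2,3,4-tetrasubstituted benzene ring are joined through one carbonyl carbon. It has no stereocentre, so the whole difficulty is regiochemical. Numbering the benzene ring from the carbon that carries the ketone (C1), it bears OH at C2, the 4-methylpentyl chain at C3, OH at C4 and hydrogen at C5 and C6. The chain therefore sits between two oxygens, where electrophilic substitution of a resorcinol does not go cleanly, and the acyl group must enter beside this array at C1 only. The pyrrole has an acidic N–H that becomes a nitrogen nucleophile toward Michael acceptors once deprotonated, and two C–Cl bonds that rule out hydrogenolysis and hot Pd/C. Their positions are easier to buy than to make. The free resorcinol is electron-rich, easily oxidised and readily attacked by electrophiles at C5, so it should appear late and never need ether protection. The enabling feature is that the ketone at C1 and the oxygens at C2 and C4 form a 1,3,5-tricarbonyl pattern: the benzene ring is the dehydrogenated form of a 4-acyl-2-alkylcyclohexane-1,3-dione. In that dione, C1–C2–C3 together with the pyrrolyl carbonyl is an open-chain 1,3-diketone carrying the side chain, and C4–C5–C6 is an acrylate unit, so a (3+3) Michael–Claisen annulation can set all four substituents at once.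

## Retrosynthesis

Target 13 is first traced to its N-protected form 11 by cutting the N–CH2 bond of a 2-(trimethylsilyl)ethoxymethyl (SEM) group; the hemiaminal 12 lies between them. The nitrogen must be blocked through the enolate chemistry, because the free N–H would be deprotonated first, would suppress ketone enolisation and would add to 8 through nitrogen. Sulfonyl and carbamate groups on an acylpyrrole are cleaved by alkoxide and Grignard reagents, and benzyl-type groups would need hydrogenolysis or oxidation at the cost of the chlorines or the resorcinol. SEM survives all steps and leaves with fluoride. The forward step must release the N–H without the liberated formaldehyde alkylating the resorcinol at C5.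

Compound 11 is traced to dione 10 without cutting a skeletal bond; only the hydrogens at C5 and C6 are restored. Forming the arene directly would need a three-carbon partner at the alkyne oxidation level, and adducts of 1,3-diketones with such acceptors tend to close through oxygen to pyranones. At the acrylate level the carbocycle is the only stable ring. The forward step must remove two hydrogens from a strongly enolised triketone without touching the pyrrole, the SEM group or the side chain.

Dione 10 is cut at C1–C6 and C3–C4, giving the open-chain diketone 7 and methyl acrylate 8, with the Michael adduct 9 between them. This cut follows the natural polarity of both partners: the central diketone carbon (C1) is the best nucleophile, the acrylate β-carbon (C6) the acceptor, the ester carbon (C4) the acyl donor and the chain methylene (C3) the second nucleophile. The neighbouring option, forming the C1–acyl bond last by acylating a preformed 2-alkyl dione, needs a regioselective dianion and is kept only as a reserve. The cut replaces a tetrasubstituted carbocycle with a linear diketone and a commodity ester, and makes one ring and two C–C bonds in one operation. The forward reaction must add once through the central carbon and then close through the chain methylene.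

Diketone 7 is cut between its central methylene and the aliphatic carbonyl, giving methyl ketone 4 and methyl ester 6. The other diketone bond would require an aliphatic methyl ketone enolate to attack a pyrrole-2-carboxylic ester. That ester is a hindered vinylogous carbamate and a poor electrophile, and the ketone could enolise on two sides. Ketone 4 has a single enolisable position and 6 is an ordinary ester. The forward crossed Claisen condensation must outrun ester self-condensation, and deprotonation of the product diketone drives it.

Ketone 4 is traced through the Weinreb amides 3 and 2 to the commercial acid 1 by cutting the acetyl C–CH3 bond, the N–SEM bond and the amide C–N bond in turn. Adding a methyl organometallic directly to 1 would need a trianion and risk over-addition, whereas the Weinreb amide stops at the ketone. Making the amide before N-alkylation avoids forming a SEM ester. Ester 6 comes from commercial 6-methylheptanoic acid 5 by esterification.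

## Roads not taken

Alternative 1: The cut runs through the pyrrole at N1–C5 and C2–C3, so the heterocycle is built last on an aryl ketone that carries the benzene substituents as methyl ethers. The amine of amino ketone A2 would displace one geminal chloride of trichloroacrolein A3 by addition–elimination. The ketone methylene, now flanked by nitrogen and carbonyl, would then condense with the aldehyde to close and aromatise the ring, giving dimethyl ether A1.
- Merits: both chlorines arrive with the three-carbon unit, no N-protecting group is needed and there is no oxidation step. In these respects it is better than the chosen plan.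
- Weak points: A2 is a primary α-amino ketone that self-condenses once free-based. A3 is an ambident electrophile; if the amine condensed at the aldehyde first, ring closure at the dichloromethylene carbon would place the chlorines at C3 and C4. The benzene pattern must still be assembled by separate aromatic chemistry, and A1 needs a double ether cleavage with a strong Lewis acid beside the pyrrole.
- Comparison: the chosen plan offers a purchased pyrrole whose chlorine positions are not in question, oxygens that are never masked, and a ring closure whose regiochemistry is fixed thermodynamically.

Alternative 2: The cut opens the benzene ring at C1–C2 and C5–C6. Diene A6, a 1-methoxy-1,3-bis(trimethylsilyloxy)butadiene carrying the 4-methylpentyl group at its C2, would add to the terminal ynone A5. The adduct would lose methanol and silyl groups to give the N-tosyl resorcinol A4.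
- Merits: the arene forms at the right oxidation level with the polarity of both partners matched (nucleophilic diene terminus to the ynone β-carbon). The sequence is convergent and probably shorter than the chosen one.
- Weak points: the diene must be a fully substituted silyl ketene acetal with the chain at an internal position. It is hindered, moisture-sensitive and less ready to adopt the reactive conformation, so open-chain Mukaiyama–Michael addition without ring closure is a real competitor. A5 is a polymerisation-prone acceptor. An N-sulfonyl group on an acylpyrrole is labile to the nucleophiles needed to make the ynone, yet must still be removed at the end.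
- Comparison: this road is better on step count and needs no dehydrogenation. The chosen plan offers stable, chromatographable intermediates and a ring closure pulled by an acidic triketone instead of a demanding cycloaddition.

Alternative 3: Both bonds to the ketone carbon are cut. Pd(PPh3)4 (zerovalent palladium) would insert into the C–I bond of iodopyrrole A8, carbon monoxide A10 would insert, and boronic acid A9 would transfer its aryl group to give the N-Boc dimethyl ether A7.
- Merits: this is the most convergent plan, with the ketone carbon drawn from a one-carbon feedstock and each half only a few steps from simple materials. On convergence it is better than the chosen plan.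
- Weak points: A9 is an electron-rich, ortho-substituted boronic acid prone to protodeboronation and slow transmetalation, which opens the way to direct biaryl coupling or stalling at the acylpalladium stage. The N-Boc acylpyrrole in A7 is base-labile. The 2-iodopyrrole A8 is a sensitive compound. The end game needs cleavage of two aryl methyl ethers, the one at C4 flanked by the alkyl chain, with a strong Lewis acid.
- Comparison: the chosen plan uses no oxygen protecting groups, no toxic gas and no transition metal, and the annulation itself encodes the 1,2,3,4-pattern.

Key step: step 6

Assumption: the β-dicarbonyl compounds 7, 9 and 10 are keto–enol tautomer mixtures; 10 is drawn as one dienol form and all tautomers are treated as the same compound.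

## Route

Step 1
Reactants: 1 4,5-dichloro-1H-pyrrole-2-carboxylic acid
Product: 2 4,5-dichloro-N-methoxy-N-methyl-1H-pyrrole-2-carboxamide
Conditions: MeNHOMe·HCl, EDC·HCl, HOBt, Et3N, CH2Cl2, 0 °C → rt
Reagents that add atoms: N,O-dimethylhydroxylamine hydrochloride, CNOC.Cl
Why: Carbodiimide amide coupling through the HOBt active ester (Weinreb amide formation); the pyrrole nitrogen is non-nucleophilic, so the acid should couple without N-protection.

Step 2
Reactants: 2 4,5-dichloro-N-methoxy-N-methyl-1H-pyrrole-2-carboxamide
Product: 3 4,5-dichloro-N-methoxy-N-methyl-1-{[2-(trimethylsilyl)ethoxy]methyl}pyrrole-2-carboxamide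
Conditions: NaH, DMF, 0 °C; then SEMCl, 0 °C → rt
Reagents that add atoms: 2-(trimethylsilyl)ethoxymethyl chloride, C[Si](C)(C)CCOCCl
Why: N-Alkylation of the pyrrolide: the N–H, acidified by the acyl group and two chlorines, is deprotonated irreversibly by NaH and the anion is alkylated at nitrogen by the reactive α-chloro ether. The SEM group removes the acidic proton and the aza-Michael site and is stable to Grignard reagent, alkoxide and quinone.

Step 3
Reactants: 3 4,5-dichloro-N-methoxy-N-methyl-1-{[2-(trimethylsilyl)ethoxy]methyl}pyrrole-2-carboxamide
Product: 4 1-(4,5-dichloro-1-{[2-(trimethylsilyl)ethoxy]methyl}pyrrol-2-yl)ethanone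
Conditions: MeMgBr, THF, 0 °C; aq. NH4Cl
Reagents that add atoms: methylmagnesium bromide, C[Mg]Br
Why: Weinreb ketone synthesis: the magnesium-chelated tetrahedral intermediate persists until the quench, so only one methyl group adds. The pyrrole C–Cl bonds should not exchange with MeMgBr at 0 °C.

Step 4
Reactants: 5 6-methylheptanoic acid
Product: 6 methyl 6-methylheptanoate
Conditions: MeOH, H2SO4 (cat.), reflux
Reagents that add atoms: methanol, CO
Why: Fischer esterification driven by the excess of methanol; the substrate has no other functional group.

Step 5
Reactants: 4 1-(4,5-dichloro-1-{[2-(trimethylsilyl)ethoxy]methyl}pyrrol-2-yl)ethanone; 6 methyl 6-methylheptanoate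
Product: 7 1-(4,5-dichloro-1-{[2-(trimethylsilyl)ethoxy]methyl}pyrrol-2-yl)-8-methylnonane-1,3-dione
Conditions: NaH (2.5 equiv), 6 (2 equiv), THF, slow addition of 4, 0 °C → reflux; aq. HCl
Reagents that add atoms: none
Why: Crossed Claisen condensation: the methyl ketone, more acidic than the ester and enolisable on one side only, is acylated by 6, and the β-diketone is removed from the equilibrium as its enolate, which is why more than two equivalents of base are used. Slow addition of 4 to base and excess ester limits ketone self-aldol.

Step 6
Reactants: 7 1-(4,5-dichloro-1-{[2-(trimethylsilyl)ethoxy]methyl}pyrrol-2-yl)-8-methylnonane-1,3-dione; 8 methyl acrylate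
Product: 10 4-[(4,5-dichloro-1-{[2-(trimethylsilyl)ethoxy]methyl}pyrrol-2-yl)carbonyl]-2-(4-methylpentyl)cyclohexane-1,3-dione (dienol tautomer drawn), via Michael adduct keto ester 9 (not isolated)
Conditions: 8 (1.1 equiv), KOtBu (0.2 equiv), tBuOH–THF, 0 °C → rt; then KOtBu (2.5 equiv), THF, rt → 50 °C; aq. HCl
Reagents that add atoms: none
Why: Catalytic KOtBu forms the enolate at the central methylene of 7, which adds in a Michael reaction to the β-carbon of 8 (arene bond C1–C6); proton transfer regenerates the base, and the reaction should stop largely at mono-adduct 9, which is more hindered and less acidic than 7. Excess KOtBu then deprotonates 9 at its central carbon and, in equilibrium or as the dianion, at the chain methylene beside the aliphatic ketone (C4 of the former nonanedione), and this carbon attacks the ester carbonyl with loss of methoxide (arene bond C3–C4). The ring closes in a 6-(enolendo)-exo-trig mode; the closest known reaction type is the Dieckmann-type Claisen cyclisation of 5-oxoalkanoates to cyclohexane-1,3-diones used in classical dihydroresorcinol and alkylresorcinol syntheses. The substrate fixes the regiochemistry: the pyrrolyl ketone has no α-hydrogen on its ring side, and attack by the central carbon or the ester α-carbon on any carbonyl would give a four-membered ring. O-Acylation to the six-membered enol lactone is reversible under alkoxide, whereas the C-acylated product is a cyclic triketone whose deprotonation is effectively irreversible and pulls the Michael, proton-transfer and lactone equilibria toward 10. The required selectivities are C- over O-alkylation and single over double Michael addition; the soft, doubly stabilised enolate, the catalytic base and the near-stoichiometric amount of 8 secure them. No lasting stereocentre is formed, because the two methine carbons of the triketo form are enolisable and both become arene carbons in step 7. The SEM group, the C–Cl bonds and the diaryl-type ketone should be inert to alkoxide at these temperatures.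

Step 7
Reactants: 10 4-[(4,5-dichloro-1-{[2-(trimethylsilyl)ethoxy]methyl}pyrrol-2-yl)carbonyl]-2-(4-methylpentyl)cyclohexane-1,3-dione
Product: 11 (4,5-dichloro-1-{[2-(trimethylsilyl)ethoxy]methyl}pyrrol-2-yl)[2,4-dihydroxy-3-(4-methylpentyl)phenyl]methanone
Conditions: DDQ (1.1 equiv), 1,4-dioxane, 90 °C
Reagents that add atoms: none
Why: Quinone dehydrogenation: DDQ abstracts hydride from C6, allylic to the C1=C2 enol of the acyl dione, giving a protonated enone; proton loss and tautomerisation of the remaining carbonyls then give the resorcinol. Aromatisation and the hydrogen bond from the C2 hydroxyl to the ketone drive the reaction, and the acyl group tempers the oxidisability of the product. The acylated, N-alkylated dichloropyrrole is too electron-poor to react with DDQ.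

Step 8
Reactants: 11 (4,5-dichloro-1-{[2-(trimethylsilyl)ethoxy]methyl}pyrrol-2-yl)[2,4-dihydroxy-3-(4-methylpentyl)phenyl]methanone
Product: 13 (4,5-dichloro-1H-pyrrol-2-yl)[2,4-dihydroxy-3-(4-methylpentyl)phenyl]methanone, via N-hydroxymethyl pyrrole 12 (not isolated)
Conditions: Bu4NF (6 equiv), H2NCH2CH2NH2 (3 equiv), THF, 65 °C; aq. NH4Cl
Reagents that add atoms: none
Why: Fluoride-induced SEM cleavage: attack at silicon triggers β-fragmentation to Me3SiF and ethylene, leaving hemiaminal 12, which expels formaldehyde because the acylated dichloropyrrolide is a good leaving group. Ethylenediamine traps the formaldehyde before it can hydroxymethylate the resorcinol at C5. The aryl chlorides and the ketone are untouched, and the excess of fluoride allows for the two phenols.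

## Compound list

1 | 4,5-dichloro-1H-pyrrole-2-carboxylic acid | OC(=O)c1cc(Cl)c(Cl)[nH]1 | starting material
2 | 4,5-dichloro-N-methoxy-N-methyl-1H-pyrrole-2-carboxamide | CON(C)C(=O)c1cc(Cl)c(Cl)[nH]1 | intermediate
3 | 4,5-dichloro-N-methoxy-N-methyl-1-{[2-(trimethylsilyl)ethoxy]methyl}pyrrole-2-carboxamide | CON(C)C(=O)c1cc(Cl)c(Cl)n1COCC[Si](C)(C)C | intermediate
4 | 1-(4,5-dichloro-1-{[2-(trimethylsilyl)ethoxy]methyl}pyrrol-2-yl)ethanone | CC(=O)c1cc(Cl)c(Cl)n1COCC[Si](C)(C)C | intermediate
5 | 6-methylheptanoic acid | CC(C)CCCCC(=O)O | starting material
6 | methyl 6-methylheptanoate | CC(C)CCCCC(=O)OC | intermediate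
7 | 1-(4,5-dichloro-1-{[2-(trimethylsilyl)ethoxy]methyl}pyrrol-2-yl)-8-methylnonane-1,3-dione | CC(C)CCCCC(=O)CC(=O)c1cc(Cl)c(Cl)n1COCC[Si](C)(C)C | intermediate
8 | methyl acrylate | C=CC(=O)OC | starting material
9 | methyl 4-[(4,5-dichloro-1-{[2-(trimethylsilyl)ethoxy]methyl}pyrrol-2-yl)carbonyl]-10-methyl-5-oxoundecanoate (Michael adduct, not isolated; racemic, enolisable centre) | COC(=O)CCC(C(=O)c1cc(Cl)c(Cl)n1COCC[Si](C)(C)C)C(=O)CCCCC(C)C | intermediate
10 | 4-[(4,5-dichloro-1-{[2-(trimethylsilyl)ethoxy]methyl}pyrrol-2-yl)carbonyl]-2-(4-methylpentyl)cyclohexane-1,3-dione (dienol tautomer drawn) | CC(C)CCCC1=C(O)CCC(C(=O)c2cc(Cl)c(Cl)n2COCC[Si](C)(C)C)=C1O | intermediate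
11 | (4,5-dichloro-1-{[2-(trimethylsilyl)ethoxy]methyl}pyrrol-2-yl)[2,4-dihydroxy-3-(4-methylpentyl)phenyl]methanone | CC(C)CCCc1c(O)ccc(C(=O)c2cc(Cl)c(Cl)n2COCC[Si](C)(C)C)c1O | intermediate
12 | [4,5-dichloro-1-(hydroxymethyl)pyrrol-2-yl][2,4-dihydroxy-3-(4-methylpentyl)phenyl]methanone (not isolated) | CC(C)CCCc1c(O)ccc(C(=O)c2cc(Cl)c(Cl)n2CO)c1O | intermediate
13 | (4,5-dichloro-1H-pyrrol-2-yl)[2,4-dihydroxy-3-(4-methylpentyl)phenyl]methanone (achiral) | CC(C)CCCc1c(O)ccc(C(=O)c2cc(Cl)c(Cl)[nH]2)c1O | target

## Step count and risks

Total step count: 8. Longest linear sequence: 7 steps (from 1 through steps 1, 2, 3, 5, 6, 7 and 8); step 4 is a one-step side branch.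

Least certain steps:

Step 6 (key step). The most likely failures are stalling after the Michael addition, a second Michael addition at the central carbon, and fragmentation by retro-Michael or alkoxide-induced retro-Claisen cleavage. These arise because the ring closure must pass through a minor enolate (or a dianion) while the released methoxide is present. Fallback: form the acyl–ring bond last. Commercial cyclohexane-1,3-dione is reductively alkylated with 4-methylpentanal (Hantzsch ester, catalytic L-proline, CH2Cl2) to give 2-(4-methylpentyl)cyclohexane-1,3-dione F1. Its dianion, formed with LiN(iPr)2 in THF at −78 °C, is C-acylated at C4 by Weinreb amide 3, whose stable tetrahedral intermediate prevents a second acylation. This fallback sets out from 3 and returns to the route at 10.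

Step 7. The dehydrogenation may be incomplete, or the electron-rich product may be over-oxidised, for instance by hydride abstraction at the benzylic methylene of the side chain, because the quinone does not distinguish well between a sluggish triketone and a phenol. Fallback: halogenation and dehydrohalogenation, as in classical alkylresorcinol ester syntheses. Compound 10 is treated with one equivalent of Br2 in DMF at 0 °C to give the bromotrione 4-bromo-4-[(4,5-dichloro-1-{[2-(trimethylsilyl)ethoxy]methyl}pyrrol-2-yl)carbonyl]-2-(4-methylpentyl)cyclohexane-1,3-dione F2. On warming, F2 loses hydrogen bromide toward C6 and tautomerises to the arene. Bromination at the alkylated carbon between the ring carbonyls would converge on the same arene by 1,4-elimination. This fallback sets out from 10 and returns at 11.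

Step 8. Loss of the hemiaminal carbon may be slow, and the released formaldehyde may hydroxymethylate the resorcinol at C5 irreversibly if the scavenger does not intercept it, because the phenoxide formed under fluoride is a strong carbon nucleophile. Fallback: reverse the last two operations. Compound 10 is treated with Bu4NF and ethylenediamine, passing through the hemiaminal 4-{[4,5-dichloro-1-(hydroxymethyl)pyrrol-2-yl]carbonyl}-2-(4-methylpentyl)cyclohexane-1,3-dione F3 to the free pyrrole 4-[(4,5-dichloro-1H-pyrrol-2-yl)carbonyl]-2-(4-methylpentyl)cyclohexane-1,3-dione F4. At this stage both nucleophilic ring carbons are fully substituted, so any formaldehyde adduct can revert by retro-aldol. F4 is then dehydrogenated with DDQ in dioxane. This fallback sets out from 10 and returns at 13.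

Step 5. Self-condensation of the enolisable ester and self-aldol of the ketone may compete with the crossed acylation and lower conversion, because both partners are enolisable under NaH. Fallback: soft-enolisation acylation with an acid chloride. Acid 5 is converted with oxalyl chloride and catalytic DMF into 6-methylheptanoyl chloride F5. F5 acylates ketone 4 at carbon in the presence of MgBr2·OEt2 and iPr2NEt in CH2Cl2, where the magnesium chelate of the product diketone prevents further acylation. This fallback sets out from 5 and 4 and returns at 7.

## Further compounds

F1 | step 6 | 2-(4-methylpentyl)cyclohexane-1,3-dione | CC(C)CCCC1C(=O)CCCC1=O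
F2 | step 7 | 4-bromo-4-[(4,5-dichloro-1-{[2-(trimethylsilyl)ethoxy]methyl}pyrrol-2-yl)carbonyl]-2-(4-methylpentyl)cyclohexane-1,3-dione (racemic, enol form drawn) | CC(C)CCCC1=C(O)CCC(Br)(C(=O)c2cc(Cl)c(Cl)n2COCC[Si](C)(C)C)C1=O
F3 | step 8 | 4-{[4,5-dichloro-1-(hydroxymethyl)pyrrol-2-yl]carbonyl}-2-(4-methylpentyl)cyclohexane-1,3-dione (dienol tautomer drawn, not isolated) | CC(C)CCCC1=C(O)CCC(C(=O)c2cc(Cl)c(Cl)n2CO)=C1O
F4 | step 8 | 4-[(4,5-dichloro-1H-pyrrol-2-yl)carbonyl]-2-(4-methylpentyl)cyclohexane-1,3-dione (dienol tautomer drawn) | CC(C)CCCC1=C(O)CCC(C(=O)c2cc(Cl)c(Cl)[nH]2)=C1O
F5 | step 5 | 6-methylheptanoyl chloride | CC(C)CCCCC(=O)Cl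
A1 | alternative 1 | (4,5-dichloro-1H-pyrrol-2-yl)[2,4-dimethoxy-3-(4-methylpentyl)phenyl]methanone | COc1ccc(C(=O)c2cc(Cl)c(Cl)[nH]2)c(OC)c1CCCC(C)C
A2 | alternative 1 | 2-amino-1-[2,4-dimethoxy-3-(4-methylpentyl)phenyl]ethanone | COc1ccc(C(=O)CN)c(OC)c1CCCC(C)C
A3 | alternative 1 | 2,3,3-trichloroprop-2-enal (trichloroacrolein) | O=CC(Cl)=C(Cl)Cl
A4 | alternative 2 | {4,5-dichloro-1-[(4-methylphenyl)sulfonyl]pyrrol-2-yl}[2,4-dihydroxy-3-(4-methylpentyl)phenyl]methanone | CC(C)CCCc1c(O)ccc(C(=O)c2cc(Cl)c(Cl)n2S(=O)(=O)c2ccc(C)cc2)c1O
A5 | alternative 2 | 1-{4,5-dichloro-1-[(4-methylphenyl)sulfonyl]pyrrol-2-yl}prop-2-yn-1-one | C#CC(=O)c1cc(Cl)c(Cl)n1S(=O)(=O)c1ccc(C)cc1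
A6 | alternative 2 | 1-methoxy-2-(4-methylpentyl)-1,3-bis(trimethylsilyloxy)buta-1,3-diene (double-bond geometry not defined) | COC(O[Si](C)(C)C)=C(CCCC(C)C)C(=C)O[Si](C)(C)C
A7 | alternative 3 | tert-butyl 2,3-dichloro-5-[2,4-dimethoxy-3-(4-methylpentyl)benzoyl]pyrrole-1-carboxylate | COc1ccc(C(=O)c2cc(Cl)c(Cl)n2C(=O)OC(C)(C)C)c(OC)c1CCCC(C)C
A8 | alternative 3 | tert-butyl 2,3-dichloro-5-iodopyrrole-1-carboxylate | CC(C)(C)OC(=O)n1c(I)cc(Cl)c1Cl
A9 | alternative 3 | [2,4-dimethoxy-3-(4-methylpentyl)phenyl]boronic acid | COc1ccc(B(O)O)c(OC)c1CCCC(C)C
A10 | alternative 3 | carbon monoxide | [C-]#[O+]
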